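**Plan**

- Retrosynthetic cuts, in order: the O7–CH3 bond; the C4a–C5 bond of ring A; the O1–C8a bond of ring C; the C4–C4a bond; the C2–C3 bond; the aryl C2'–geranyl bond.
- Forward: ring B is geranylated, the chain C2–C8 with a dioxinone (C7, C6, C5) is attached, ring C (dihydropyranone) closes first, ring A closes last, and one O-methylation finishes the target.
- Enabling feature: ring A carries oxygen on C5, C7 and C8a and the C4 acyl carbon on C4a (an acylphloroglucinol). This pattern arises when C4a, the α-carbon of the ring C vinylogous ester, attacks a ketene carbon C5, so a dioxinone hung on C8 of a preformed pyranone gives ring A directly.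
- Stereochemistry: the only stereocentre, C2 (S), is set by a catalytic enantioselective Mukaiyama aldol addition, and its C–O bond is never broken afterwards. The E-alkene comes in with geranyl bromide.

Key step: step 8

Shorthand: flavanone numbering (O1, C2 to C8a) is used for the chain throughout; geranyl = (2E)-3,7-dimethylocta-2,6-dien-1-yl.

Assumption: in step 2 the (S)-configured ligand is taken to expose the Si face of the aldehyde, which gives the 3S alcohol; if the sense is the reverse, the (R)-ligand is used and nothing else changes.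

**Step 1**
Reactants: 1 veratraldehyde; 2 geranyl bromide
Product: 6 2-geranyl-3,4-dimethoxybenzaldehyde, via lithium α-amino alkoxide 3 (not isolated), via C2-lithiated α-amino alkoxide 4 (not isolated), via geranylated α-amino alkoxide 5 (not isolated)
Conditions: Me2NCH2CH2NHMe, n-BuLi, THF, −20 °C; n-BuLi (3 equiv), −20 °C; CuBr·SMe2 (10 mol %), 2 (4 equiv), −78 °C → rt; 1 M HCl
Reagents that add atoms: none
Why: Directed ortho-metalation, in which the α-amino alkoxide formed in the flask and the 3-methoxy group together steer n-BuLi to C2, followed by copper-catalysed SN2 allylation by the primary allylic bromide (E-alkene kept) and release of the aldehyde by aqueous acid.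

**Step 2**
Reactants: 6 2-geranyl-3,4-dimethoxybenzaldehyde
Product: 8 methyl (3S)-3-(2-geranyl-3,4-dimethoxyphenyl)-3-hydroxypropanoate, via trimethylsilyl ether 7 (not isolated)
Conditions: Ti(OiPr)4, (S)-2-[(3-bromo-5-tert-butyl-2-hydroxybenzylidene)amino]-2'-hydroxy-1,1'-binaphthyl, 3,5-di-tert-butylsalicylic acid (5 mol % each), Et2O, 0 °C; then 1 M HCl, THF, 0 °C
Reagents that add atoms: 1-methoxy-1-(trimethylsilyloxy)ethene, C=C(OC)O[Si](C)(C)C
Why: Catalytic enantioselective Mukaiyama aldol addition in which the chiral titanium Lewis acid should expose the Si face of the aldehyde to the silyl ketene acetal and so set C2 as S, under conditions mild enough to avoid a Prins reaction with the ortho-geranyl chain.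

**Step 3**
Reactants: 8 methyl (3S)-3-(2-geranyl-3,4-dimethoxyphenyl)-3-hydroxypropanoate
Product: 9 methyl (3S)-3-(tert-butyldimethylsilyloxy)-3-(2-geranyl-3,4-dimethoxyphenyl)propanoate
Conditions: TBSOTf, 2,6-lutidine, CH2Cl2, −78 → 0 °C
Reagents that add atoms: tert-butyldimethylsilyl triflate, CC(C)(C)[Si](C)(C)OS(=O)(=O)C(F)(F)F
Why: Standard silylation of a hindered secondary benzylic alcohol with a silyl triflate and a hindered base, which blocks retro-aldol and elimination in the basic steps that follow.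

**Step 4**
Reactants: 9 methyl (3S)-3-(tert-butyldimethylsilyloxy)-3-(2-geranyl-3,4-dimethoxyphenyl)propanoate
Product: 10 (3S)-3-(tert-butyldimethylsilyloxy)-3-(2-geranyl-3,4-dimethoxyphenyl)-N-methoxy-N-methylpropanamide
Conditions: MeNH(OMe)·HCl, i-PrMgCl, THF, −20 → 0 °C
Reagents that add atoms: N,O-dimethylhydroxylamine hydrochloride, CNOC.Cl
Why: Aminolysis of the methyl ester by the magnesium amide of N,O-dimethylhydroxylamine (Weinreb amide formation) is fast below 0 °C and should leave the β-silyloxy stereocentre and both alkenes untouched.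

**Step 5**
Reactants: 11 2,2,6-trimethyl-4H-1,3-dioxin-4-one
Product: 13 2,2-dimethyl-6-(2-oxopropyl)-4H-1,3-dioxin-4-one, via lithium dienolate 12 (not isolated)
Conditions: 11 (2 equiv), LiN(SiMe3)2 (2 equiv), THF, −78 °C; AcCl (1 equiv), −78 °C; aq. NH4Cl
Reagents that add atoms: acetyl chloride, CC(=O)Cl
Why: γ-Selective crossed Claisen acylation of the dioxinone lithium dienolate by an acid chloride, a standard entry to keto-dioxinones, with the second equivalent of dienolate absorbing the more acidic product.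

**Step 6**
Reactants: 13 2,2-dimethyl-6-(2-oxopropyl)-4H-1,3-dioxin-4-one; 10 (3S)-3-(tert-butyldimethylsilyloxy)-3-(2-geranyl-3,4-dimethoxyphenyl)-N-methoxy-N-methylpropanamide
Product: 15 6-[(6S)-6-(tert-butyldimethylsilyloxy)-6-(2-geranyl-3,4-dimethoxyphenyl)-2,4-dioxohexyl]-2,2-dimethyl-4H-1,3-dioxin-4-one, via dilithio dianion 14 (not isolated)
Conditions: 13 (2 equiv), LiN(i-Pr)2 (4 equiv), THF, −78 → −40 °C; then 10, −78 → −30 °C; aq. NH4Cl (pH 6)
Reagents that add atoms: none
Why: Claisen-type acylation (Weinreb ketone synthesis) at the more reactive terminal carbanion of the keto-dioxinone dianion forms C4–C4a, a standard route to diketo-dioxinones, and the ketone is released only on quenching so that over-addition and proton transfer to unreacted dianion are avoided.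

**Step 7**
Reactants: 15 6-[(6S)-6-(tert-butyldimethylsilyloxy)-6-(2-geranyl-3,4-dimethoxyphenyl)-2,4-dioxohexyl]-2,2-dimethyl-4H-1,3-dioxin-4-one
Product: 18 (2S)-6-[(2,2-dimethyl-4-oxo-4H-1,3-dioxin-6-yl)methyl]-2-(2-geranyl-3,4-dimethoxyphenyl)-2,3-dihydro-4H-pyran-4-one, via hydroxy diketone 16 (not isolated), via cyclic hemiketal 17 (not isolated)
Conditions: HF·pyridine, pyridine, THF, 0 °C → rt; then PPTS (10 mol %), 4 Å MS, CH2Cl2, rt
Reagents that add atoms: none
Why: Cyclodehydration of a δ-hydroxy-β-diketone, in which fluoride frees the C2 hydroxyl, this adds 6-exo-trig to the C8a ketone and mild acid dehydrates the hemiketal toward C4a to the conjugated vinylogous ester, with no bond to C2 broken and with C8a tied into ring C before the base-promoted aldol-mode aromatisation can begin.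

**Step 8**
Reactants: 18 (2S)-6-[(2,2-dimethyl-4-oxo-4H-1,3-dioxin-6-yl)methyl]-2-(2-geranyl-3,4-dimethoxyphenyl)-2,3-dihydro-4H-pyran-4-one
Product: 21 (2S)-2-(2-geranyl-3,4-dimethoxyphenyl)-5,7-dihydroxychroman-4-one, via acylketene 19 (not isolated), via cyclohexadienone 20 (not isolated)
Conditions: dry PhMe (0.005 M, slow addition of 18), 110 °C
Reagents that add atoms: none
Why: Proposed new method: near 110 °C the dioxinone of 18 should lose acetone by retro-[4+2] to give acylketene 19, whose C7 ketone enolises toward the doubly activated C8 methylene so that C4a=C8a, C8=C7 and C6=C5 line up as a trienyl ketene. Thermal 6π-electrocyclisation (seen the other way, a 6-(enolendo)-exo-dig C-acylation by the α-carbon of the vinylogous ester) forms C4a–C5 and closes ring A as cyclohexadienone 20, which should tautomerise at once to the phloroglucinol ring of 21. The closest known reaction types are the thermolysis of diketo-dioxinones to acylketenes that aromatise to resorcylates and the electrocyclisation of dienylketenes to phenols; new here is the capture of the ketene by a dihydropyranone carbon. No stereocentre is created, and C2 is spared because the medium is neutral and the C2–O1 bond is never at risk. The step needs Claisen-mode over aldol-mode folding and ring closure over intermolecular ketene capture: the first is secured because C8a is locked as an enol ether in ring C, so that attack of C6 on C4 would give a bridged ring that cannot aromatise, and the second by high dilution and slow addition.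

**Step 9**
Reactants: 21 (2S)-2-(2-geranyl-3,4-dimethoxyphenyl)-5,7-dihydroxychroman-4-one
Product: 22 (2S)-2-(2-geranyl-3,4-dimethoxyphenyl)-5-hydroxy-7-methoxychroman-4-one
Conditions: Me3SiCHN2 (1.2 equiv), MeOH/PhMe (1:4), 0 °C → rt
Reagents that add atoms: trimethylsilyldiazomethane, C[Si](C)(C)C=[N+]=[N-]
Why: Neutral diazoalkane O-methylation should take the acidic 7-hydroxyl (para to the ketone) and leave the hydrogen-bonded 5-hydroxyl alone, while avoiding the base-induced ring opening to a chalcone that would scramble C2.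

**Compound list**

1 | veratraldehyde (3,4-dimethoxybenzaldehyde) | COc1ccc(C=O)cc1OC | starting material
2 | geranyl bromide ((2E)-1-bromo-3,7-dimethylocta-2,6-diene) | CC(C)=CCC/C(C)=C/CBr | starting material
3 | lithium (3,4-dimethoxyphenyl){[2-(dimethylamino)ethyl](methyl)amino}methanolate, formed in the flask | [Li]OC(N(C)CCN(C)C)c1ccc(OC)c(OC)c1 | intermediate
4 | 2-lithio derivative of 3, formed in the flask | [Li]OC(N(C)CCN(C)C)c1ccc(OC)c(OC)c1[Li] | intermediate
5 | 2-geranyl derivative of 3, formed in the flask | [Li]OC(N(C)CCN(C)C)c1ccc(OC)c(OC)c1C/C=C(\C)CCC=C(C)C | intermediate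
6 | 2-geranyl-3,4-dimethoxybenzaldehyde | COc1ccc(C=O)c(C/C=C(\C)CCC=C(C)C)c1OC | intermediate
7 | methyl (3S)-3-(2-geranyl-3,4-dimethoxyphenyl)-3-(trimethylsilyloxy)propanoate, formed in the flask | COC(=O)C[C@H](O[Si](C)(C)C)c1ccc(OC)c(OC)c1C/C=C(\C)CCC=C(C)C | intermediate
8 | methyl (3S)-3-(2-geranyl-3,4-dimethoxyphenyl)-3-hydroxypropanoate | COC(=O)C[C@H](O)c1ccc(OC)c(OC)c1C/C=C(\C)CCC=C(C)C | intermediate
9 | methyl (3S)-3-(tert-butyldimethylsilyloxy)-3-(2-geranyl-3,4-dimethoxyphenyl)propanoate | COC(=O)C[C@H](O[Si](C)(C)C(C)(C)C)c1ccc(OC)c(OC)c1C/C=C(\C)CCC=C(C)C | intermediate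
10 | (3S)-3-(tert-butyldimethylsilyloxy)-3-(2-geranyl-3,4-dimethoxyphenyl)-N-methoxy-N-methylpropanamide | CON(C)C(=O)C[C@H](O[Si](C)(C)C(C)(C)C)c1ccc(OC)c(OC)c1C/C=C(\C)CCC=C(C)C | intermediate
11 | 2,2,6-trimethyl-4H-1,3-dioxin-4-one | CC1=CC(=O)OC(C)(C)O1 | starting material
12 | lithium dienolate of 11 (lithium 2,2-dimethyl-6-methylidene-6H-1,3-dioxin-4-olate), formed in the flask | C=C1C=C(O[Li])OC(C)(C)O1 | intermediate
13 | 2,2-dimethyl-6-(2-oxopropyl)-4H-1,3-dioxin-4-one | CC(=O)CC1=CC(=O)OC(C)(C)O1 | intermediate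
14 | dilithio dianion of 13, formed in the flask | C=C(O[Li])C=C1C=C(O[Li])OC(C)(C)O1 | intermediate
15 | 6-[(6S)-6-(tert-butyldimethylsilyloxy)-6-(2-geranyl-3,4-dimethoxyphenyl)-2,4-dioxohexyl]-2,2-dimethyl-4H-1,3-dioxin-4-one | CC1(C)OC(=CC(=O)O1)CC(=O)CC(=O)C[C@H](O[Si](C)(C)C(C)(C)C)c1ccc(OC)c(OC)c1C/C=C(\C)CCC=C(C)C | intermediate
16 | 6-[(6S)-6-(2-geranyl-3,4-dimethoxyphenyl)-6-hydroxy-2,4-dioxohexyl]-2,2-dimethyl-4H-1,3-dioxin-4-one, formed in the flask | CC1(C)OC(=CC(=O)O1)CC(=O)CC(=O)C[C@H](O)c1ccc(OC)c(OC)c1C/C=C(\C)CCC=C(C)C | intermediate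
17 | 6-{[(6S)-6-(2-geranyl-3,4-dimethoxyphenyl)-2-hydroxy-4-oxotetrahydro-2H-pyran-2-yl]methyl}-2,2-dimethyl-4H-1,3-dioxin-4-one (both hemiketal epimers), formed in the flask | CC1(C)OC(=CC(=O)O1)CC1(O)CC(=O)C[C@@H](c2ccc(OC)c(OC)c2C/C=C(\C)CCC=C(C)C)O1 | intermediate
18 | (2S)-6-[(2,2-dimethyl-4-oxo-4H-1,3-dioxin-6-yl)methyl]-2-(2-geranyl-3,4-dimethoxyphenyl)-2,3-dihydro-4H-pyran-4-one | CC1(C)OC(=CC(=O)O1)CC1=CC(=O)C[C@@H](c2ccc(OC)c(OC)c2C/C=C(\C)CCC=C(C)C)O1 | intermediate
19 | (2S)-6-(2,4-dioxobut-3-en-1-yl)-2-(2-geranyl-3,4-dimethoxyphenyl)-2,3-dihydro-4H-pyran-4-one (acylketene), formed in the flask | O=C=CC(=O)CC1=CC(=O)C[C@@H](c2ccc(OC)c(OC)c2C/C=C(\C)CCC=C(C)C)O1 | intermediate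
20 | (2S)-2-(2-geranyl-3,4-dimethoxyphenyl)-7-hydroxy-2,3-dihydro-4H-chromene-4,5(4aH)-dione, formed in the flask | O=C1C=C(O)C=C2O[C@H](c3ccc(OC)c(OC)c3C/C=C(\C)CCC=C(C)C)CC(=O)C12 | intermediate
21 | (2S)-2-(2-geranyl-3,4-dimethoxyphenyl)-5,7-dihydroxychroman-4-one | Oc1cc(O)c2c(c1)O[C@H](c1ccc(OC)c(OC)c1C/C=C(\C)CCC=C(C)C)CC2=O | intermediate
22 | (2S)-2-(2-geranyl-3,4-dimethoxyphenyl)-5-hydroxy-7-methoxychroman-4-one | COc1cc(O)c2c(c1)O[C@H](c1ccc(OC)c(OC)c1C/C=C(\C)CCC=C(C)C)CC2=O | target

**Step count and risks**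

Total steps: 9. Longest linear sequence: 8 (steps 1, 2, 3, 4, 6, 7, 8, 9); step 5 is a one-step side branch.

Step 8 (the step proposed as new). The acylketene may be consumed by dimerisation, by traces of water or by the phenols of product already formed before the weakly nucleophilic C4a closes on it. The fallback brings ring A in as a ready-made arene and closes ring C by O–aryl bond formation, which keeps the C2–O bond and so the configuration. It sets out from amide 10. Addition of (2-fluoro-4,6-dimethoxyphenyl)lithium (from 2-bromo-1-fluoro-3,5-dimethoxybenzene and n-BuLi, THF, −78 °C) should give the aryl ketone (3S)-3-(tert-butyldimethylsilyloxy)-1-(2-fluoro-4,6-dimethoxyphenyl)-3-(2-geranyl-3,4-dimethoxyphenyl)propan-1-one F1. Bu4NF in THF should remove the silyl group, and the alkoxide set free should displace the ortho-fluoride activated by the ketone (intramolecular SNAr) to give (2S)-2-(2-geranyl-3,4-dimethoxyphenyl)-5,7-dimethoxychroman-4-one F2. MgI2·OEt2 in THF should then cleave only the 5-methoxy group, which chelates with the C4 carbonyl, and so return to the route at target 22.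

Step 6. Proton transfer from the α-methylene of amide 10 to the dianion, followed by loss of silanolate, may compete with acylation, and the diketo-dioxinone may begin aldol-mode aromatisation during the quench. The fallback replaces acylation by aldol addition and oxidation. It sets out from amide 10: reduction with i-Bu2AlH (THF, −78 °C) should give the aldehyde (3S)-3-(tert-butyldimethylsilyloxy)-3-(2-geranyl-3,4-dimethoxyphenyl)propanal F3. Addition of dianion 14 at −78 °C should give the β-hydroxy ketone 6-[(6S)-6-(tert-butyldimethylsilyloxy)-6-(2-geranyl-3,4-dimethoxyphenyl)-4-hydroxy-2-oxohexyl]-2,2-dimethyl-4H-1,3-dioxin-4-one F4, as a mixture of carbinol epimers that does not matter. Dess–Martin oxidation buffered with NaHCO3 should then return to the route at diketo-dioxinone 15.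

Step 7. Once the C2 hydroxyl is free, aldol-mode cyclisation of the 1,3-diketone onto the dioxinone (resorcylate formation), or acid-induced ionisation of the p-alkoxybenzylic C2–O bond, may outrun hemiketalisation and dehydration. The fallback closes ring C while C4 is still an alcohol, so that no 1,3-diketone ever sits next to the dioxinone; it thereby also bypasses step 6. It sets out from amide 10 and uses aldehyde F3 and aldol adduct F4 described above. Desilylation and ketalisation of F4 in one operation (HF·pyridine, THF; then MeOH, HC(OMe)3, PPTS) should give the cyclic methyl ketal 6-{[(6S)-6-(2-geranyl-3,4-dimethoxyphenyl)-4-hydroxy-2-methoxytetrahydro-2H-pyran-2-yl]methyl}-2,2-dimethyl-4H-1,3-dioxin-4-one F5. Dess–Martin oxidation should give the ketone 6-{[(6S)-6-(2-geranyl-3,4-dimethoxyphenyl)-2-methoxy-4-oxotetrahydro-2H-pyran-2-yl]methyl}-2,2-dimethyl-4H-1,3-dioxin-4-one F6. Warming F6 with PPTS in benzene should eliminate methanol and return to the route at pyranone 18.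

**Further compounds**

F1 | step 8 | (3S)-3-(tert-butyldimethylsilyloxy)-1-(2-fluoro-4,6-dimethoxyphenyl)-3-(2-geranyl-3,4-dimethoxyphenyl)propan-1-one | COc1cc(F)c(C(=O)C[C@H](O[Si](C)(C)C(C)(C)C)c2ccc(OC)c(OC)c2C/C=C(\C)CCC=C(C)C)c(OC)c1
F2 | step 8 | (2S)-2-(2-geranyl-3,4-dimethoxyphenyl)-5,7-dimethoxychroman-4-one | COc1cc(OC)c2c(c1)O[C@H](c1ccc(OC)c(OC)c1C/C=C(\C)CCC=C(C)C)CC2=O
F3 | step 6 | (3S)-3-(tert-butyldimethylsilyloxy)-3-(2-geranyl-3,4-dimethoxyphenyl)propanal | O=CC[C@H](O[Si](C)(C)C(C)(C)C)c1ccc(OC)c(OC)c1C/C=C(\C)CCC=C(C)C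
F4 | step 6 | 6-[(6S)-6-(tert-butyldimethylsilyloxy)-6-(2-geranyl-3,4-dimethoxyphenyl)-4-hydroxy-2-oxohexyl]-2,2-dimethyl-4H-1,3-dioxin-4-one | CC1(C)OC(=CC(=O)O1)CC(=O)CC(O)C[C@H](O[Si](C)(C)C(C)(C)C)c1ccc(OC)c(OC)c1C/C=C(\C)CCC=C(C)C
F5 | step 7 | 6-{[(6S)-6-(2-geranyl-3,4-dimethoxyphenyl)-4-hydroxy-2-methoxytetrahydro-2H-pyran-2-yl]methyl}-2,2-dimethyl-4H-1,3-dioxin-4-one | CC1(C)OC(=CC(=O)O1)CC1(OC)CC(O)C[C@@H](c2ccc(OC)c(OC)c2C/C=C(\C)CCC=C(C)C)O1
F6 | step 7 | 6-{[(6S)-6-(2-geranyl-3,4-dimethoxyphenyl)-2-methoxy-4-oxotetrahydro-2H-pyran-2-yl]methyl}-2,2-dimethyl-4H-1,3-dioxin-4-one | CC1(C)OC(=CC(=O)O1)CC1(OC)CC(=O)C[C@@H](c2ccc(OC)c(OC)c2C/C=C(\C)CCC=C(C)C)O1
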